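The key step exploits ring A, in which C7 and C8a both bear oxygen in a 1,3 relation while C4a, next to C8a, carries the only carbon substituent: this is the pattern of a cyclohexane-1,3-dione alkylated at its 4-position. Ring A is therefore disconnected at C4a–C5 and C7–C8. A methyl ketone that already holds the protected ring B and the S-configured C2 carbinol as its silyl ether is annulated with methyl acrylate by Michael addition and Claisen condensation in one operation, giving the carbocycle with both oxygens in place. The C2 hydroxyl then closes the pyran ring onto the C8a carbonyl with retention, one dehydrogenation aromatises ring A, and the catechol is unmasked last.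

Key step: step 11

Remarks and assumptions:
- Flavan numbering is used (O1, C2, C3, C4, C4a, C5 to C8, C8a). Ar = 3,4-bis(methoxymethoxy)-2,5-bis(3-methylbut-2-enyl)phenyl.
- The C4a centre formed in step 11 is carried as a mixture of epimers in compounds 18 to 23; this is harmless because C4a becomes aromatic in step 13.
- Steps 1 to 4 are twofold reactions of one kind on the two catechol oxygens or the two allyl groups. Each is written as a single step without the mono-reacted stage. Where a reagent is consumed twice, its second equivalent is entered under "Reagents that add atoms".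

Step 1
Reactants: 1 4-bromocatechol; 2 allyl bromide
Product: 3 4-bromo-1,2-bis(prop-2-enyloxy)benzene
Conditions: allyl bromide (2.5 equiv in all), K2CO3 (3 equiv), acetone, reflux, N2
Reagents that add atoms: allyl bromide (second equivalent of 2), C=CCBr
Why: Twofold Williamson ether synthesis in which each of the two phenoxides is alkylated by one equivalent of the reactive primary allylic bromide under carbonate conditions that leave the aryl bromide untouched.

Step 2
Reactants: 3 4-bromo-1,2-bis(prop-2-enyloxy)benzene
Product: 4 4-bromo-3,6-di(prop-2-enyl)benzene-1,2-diol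
Conditions: PhNEt2, 195 °C, N2
Reagents that add atoms: none
Why: Double aromatic Claisen rearrangement in which each allyl ether has one free ortho carbon (C6 for the ether on O1, C3 for the ether on O2) where the [3,3] shift ends in irreversible tautomerisation, whereas a para migration would need a first shift onto an oxygen-bearing ring carbon followed by a Cope step and should not compete.

Step 3
Reactants: 4 4-bromo-3,6-di(prop-2-enyl)benzene-1,2-diol
Product: 5 1-bromo-3,4-bis(methoxymethoxy)-2,5-di(prop-2-enyl)benzene
Conditions: MOMCl (2.5 equiv in all), iPr2NEt (3 equiv), CH2Cl2, 0 °C to rt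
Reagents that add atoms: chloromethyl methyl ether (MOMCl, first equivalent), COCCl; chloromethyl methyl ether (MOMCl, second equivalent), COCCl
Why: O-alkylation of both phenols with the reactive chloromethyl ether gives the bis-acetal, which withstands the organolithium, alkoxide and amide bases used later and can be removed at the end without hydrogenolysis.

Step 4
Reactants: 5 1-bromo-3,4-bis(methoxymethoxy)-2,5-di(prop-2-enyl)benzene; 6 2-methylbut-2-ene
Product: 7 1-bromo-3,4-bis(methoxymethoxy)-2,5-bis(3-methylbut-2-enyl)benzene (ArBr)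
Conditions: second-generation Grubbs catalyst (H2IMes)(PCy3)Cl2Ru=CHPh (5 mol%), 2-methylbut-2-ene (large excess)/CH2Cl2, 40 °C, sealed vessel
Reagents that add atoms: 2-methylbut-2-ene (second equivalent of 6), CC=C(C)C
Why: Olefin cross-metathesis of each terminal allyl group with the trisubstituted alkene turns allyl into prenyl with loss of propene, leaves aryl bromide and acetals untouched and raises no E/Z question because the new alkene end is gem-dimethyl.

Step 5
Reactants: 8 5-oxohexanoic acid
Product: 10 N-methoxy-N-methyl-5-oxohexanamide, via acyl imidazolide 9 (not isolated)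
Conditions: 1,1'-carbonyldiimidazole, CH2Cl2, rt; then MeNHOMe·HCl, rt
Reagents that add atoms: N,O-dimethylhydroxylamine hydrochloride, CNOC.Cl
Why: Weinreb amide formation by activation of the acid as its acyl imidazolide and aminolysis under near-neutral conditions that leave the methyl ketone intact.

Step 6
Reactants: 10 N-methoxy-N-methyl-5-oxohexanamide
Product: 11 N-methoxy-N-methyl-4-(2-methyl-1,3-dioxolan-2-yl)butanamide
Conditions: HOCH2CH2OH, p-TsOH (cat.), PhH, reflux, Dean–Stark
Reagents that add atoms: ethylene glycol, OCCO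
Why: Acid-catalysed ketalisation with azeotropic removal of water masks the methyl ketone as a dioxolane so that only the amide carbonyl remains electrophilic toward the aryllithium.

Step 7
Reactants: 7 1-bromo-3,4-bis(methoxymethoxy)-2,5-bis(3-methylbut-2-enyl)benzene; 11 N-methoxy-N-methyl-4-(2-methyl-1,3-dioxolan-2-yl)butanamide
Product: 13 1-Ar-4-(2-methyl-1,3-dioxolan-2-yl)butan-1-one, via aryllithium 12 (not isolated)
Conditions: n-BuLi, THF, −78 °C; then 11, −78 to 0 °C; aq. NH4Cl
Reagents that add atoms: none
Why: Bromine–lithium exchange followed by Weinreb ketone synthesis, in which the aryllithium adds once to the N-methoxy-N-methylamide to form a chelated tetrahedral intermediate that releases the aryl ketone only on aqueous quench, while ketal, acetals and prenyl groups are inert at low temperature.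

Step 8
Reactants: 13 1-Ar-4-(2-methyl-1,3-dioxolan-2-yl)butan-1-one
Product: 14 (1S)-1-Ar-4-(2-methyl-1,3-dioxolan-2-yl)butan-1-ol
Conditions: RuCl(p-cymene)[(S,S)-TsDPEN] (2 mol%), HCO2H/Et3N (5:2), DMF, 40 °C
Reagents that add atoms: none
Why: Noyori asymmetric transfer hydrogenation in which the (S,S)-TsDPEN ruthenium hydride distinguishes the aryl from the alkyl side of the ketone through the contact between its arene ligand and the substrate aryl ring and should therefore give the S benzylic alcohol, as it does for aryl alkyl ketones in general, without reducing the isolated prenyl alkenes.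

Step 9
Reactants: 14 (1S)-1-Ar-4-(2-methyl-1,3-dioxolan-2-yl)butan-1-ol
Product: 15 tert-butyl{(1S)-1-Ar-4-(2-methyl-1,3-dioxolan-2-yl)butoxy}dimethylsilane
Conditions: TBSCl, imidazole, DMAP (cat.), DMF, rt to 40 °C
Reagents that add atoms: tert-butyldimethylsilyl chloride (TBSCl), CC(C)(C)[Si](C)(C)Cl
Why: Silylation of the secondary benzylic alcohol through the N-silylimidazolium species under neutral conditions that leave the dioxolane and the methoxymethyl acetals untouched gives an ether that is stable to alkoxide and prevents oxa-Michael addition or lactol formation by the free hydroxyl in the key step.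

Step 10
Reactants: 15 tert-butyl{(1S)-1-Ar-4-(2-methyl-1,3-dioxolan-2-yl)butoxy}dimethylsilane
Product: 16 (6S)-6-Ar-6-(tert-butyldimethylsilyloxy)hexan-2-one
Conditions: PPTS (cat.), acetone/H2O, 50 °C
Reagents that add atoms: water, O
Why: Mild acid-catalysed ketal hydrolysis liberates the methyl ketone, the weakly acidic pyridinium salt being too mild to cleave the hindered secondary silyl ether or the aryl acetals or to affect the prenyl groups.

Step 11
Reactants: 16 (6S)-6-Ar-6-(tert-butyldimethylsilyloxy)hexan-2-one; 17 methyl acrylate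
Product: 19 4-[(3S)-3-Ar-3-(tert-butyldimethylsilyloxy)propyl]cyclohexane-1,3-dione, via keto ester Michael adduct 18 (not isolated)
Conditions: KOtBu (2.2 equiv), THF, 0 °C; 17 (1.05 equiv, slow addition), 0 °C to rt; cold 1 M HCl to pH 4
Reagents that add atoms: none
Why: Potassium tert-butoxide equilibrates the ketone enolates, the more substituted enolate at C3 of the hexanone (the future C4a) adds to methyl acrylate in a Michael reaction that forms C4a–C5, and after proton transfer the methyl-side enolate (future C8) attacks the ester carbonyl (future C7) in an intramolecular Claisen condensation with loss of methoxide. The closest known reaction type is the base-mediated consecutive Michael–Claisen [3+3] annulation of methyl ketones with acrylates to 4-substituted cyclohexane-1,3-diones. Ring A closes in a 6-(enolendo)-exo-trig mode, since the ester carbonyl attacked by the enolate carbon lies outside the forming ring. The only new stereocentre, C4a, is not controlled and need not be, because it is epimerisable and becomes aromatic in step 13, while the remote C2 carbinol is not enolisable and is protected, so its configuration is untouched. The step needs Michael addition at the methylene and not the methyl carbon: equilibrating alkoxide conditions favour the more substituted enolate, the methylene adduct closes through the unhindered methyl enolate faster than the isomeric adduct could close through a hindered one, and deprotonation of the acidic dione makes this closure irreversible. It also needs a single acrylate addition, which slow addition of one equivalent of acrylate to an excess of base should secure.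

Step 12
Reactants: 19 4-[(3S)-3-Ar-3-(tert-butyldimethylsilyloxy)propyl]cyclohexane-1,3-dione
Product: 21 (2S)-2-Ar-2,3,4,4a,5,6-hexahydro-7H-chromen-7-one, via hydroxy dione 20 (not isolated)
Conditions: Bu4NF, AcOH, THF, rt; then PPTS (cat.), PhH, 4 Å molecular sieves, 40 °C
Reagents that add atoms: none
Why: Fluoride cleaves the silyl ether and the freed C2 hydroxyl adds to the nearer dione carbonyl (C8a) to give a six-membered hemiketal that dehydrates under weak acid to the conjugated vinylogous ester (intramolecular vinylogous esterification), so the C2–O bond is never broken and the S configuration is retained, whereas attack on the distant carbonyl would need an eight-membered bridged ring and the acid is kept too weak to ionise the benzylic carbinol.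

Step 13
Reactants: 21 (2S)-2-Ar-2,3,4,4a,5,6-hexahydro-7H-chromen-7-one
Product: 25 (2S)-2-Ar-3,4-dihydro-2H-chromen-7-ol, via C6 selenide 22 (not isolated), via C6 selenoxide 23 (not isolated), via cross-conjugated dienone 24 (not isolated)
Conditions: LiN(iPr)2, THF, −78 °C; PhSeBr (1.0 equiv), −78 °C; aq. NH4Cl; then crude selenide, NaIO4, NaHCO3, THF/MeOH/H2O, 0 °C to rt
Reagents that add atoms: none
Why: Kinetic deprotonation of the vinylogous ester occurs at the alpha-prime carbon C6, selenenylation there and periodate oxidation (chosen because it forms no peracid that could epoxidise the prenyl groups) give a selenoxide that undergoes syn elimination toward C5, and the resulting cyclohexadienone bearing a hydrogen at C4a tautomerises irreversibly to the C7 phenol, which aromatises ring A, removes the C4a centre and leaves C2 untouched.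

Step 14
Reactants: 25 (2S)-2-Ar-3,4-dihydro-2H-chromen-7-ol
Product: 26 Kazinol A
Conditions: HCl (1 M in MeOH), 0 °C to rt, Ar
Reagents that add atoms: none
Why: Acid-catalysed acetal cleavage transfers both methoxymethyl groups to methanol as dimethoxymethane under conditions dilute and cold enough to avoid cyclisation of the ortho-prenyl phenols to chromans or ionisation of the benzylic C2–O bond.

Compound list (Ar = 3,4-bis(methoxymethoxy)-2,5-bis(3-methylbut-2-enyl)phenyl)
1 | 4-bromocatechol (4-bromobenzene-1,2-diol) | Oc1ccc(Br)cc1O | starting material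
2 | allyl bromide (3-bromoprop-1-ene) | C=CCBr | starting material
3 | 4-bromo-1,2-bis(prop-2-enyloxy)benzene | C=CCOc1ccc(Br)cc1OCC=C | intermediate
4 | 4-bromo-3,6-di(prop-2-enyl)benzene-1,2-diol | Oc1c(O)c(CC=C)c(Br)cc1CC=C | intermediate
5 | 1-bromo-3,4-bis(methoxymethoxy)-2,5-di(prop-2-enyl)benzene | COCOc1c(OCOC)c(CC=C)c(Br)cc1CC=C | intermediate
6 | 2-methylbut-2-ene | CC=C(C)C | starting material
7 | 1-bromo-3,4-bis(methoxymethoxy)-2,5-bis(3-methylbut-2-enyl)benzene (ArBr) | COCOc1c(OCOC)c(CC=C(C)C)c(Br)cc1CC=C(C)C | intermediate
8 | 5-oxohexanoic acid | CC(=O)CCCC(=O)O | starting material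
9 | 1-(1H-imidazol-1-yl)hexane-1,5-dione (acyl imidazolide) | CC(=O)CCCC(=O)n1ccnc1 | intermediate
10 | N-methoxy-N-methyl-5-oxohexanamide | CON(C)C(=O)CCCC(C)=O | intermediate
11 | N-methoxy-N-methyl-4-(2-methyl-1,3-dioxolan-2-yl)butanamide | CON(C)C(=O)CCCC1(C)OCCO1 | intermediate
12 | [3,4-bis(methoxymethoxy)-2,5-bis(3-methylbut-2-enyl)phenyl]lithium (ArLi) | [Li]c1cc(CC=C(C)C)c(OCOC)c(OCOC)c1CC=C(C)C | intermediate
13 | 1-Ar-4-(2-methyl-1,3-dioxolan-2-yl)butan-1-one | CC1(CCCC(=O)c2cc(CC=C(C)C)c(OCOC)c(OCOC)c2CC=C(C)C)OCCO1 | intermediate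
14 | (1S)-1-Ar-4-(2-methyl-1,3-dioxolan-2-yl)butan-1-ol | CC1(CCC[C@H](O)c2cc(CC=C(C)C)c(OCOC)c(OCOC)c2CC=C(C)C)OCCO1 | intermediate
15 | tert-butyl{(1S)-1-Ar-4-(2-methyl-1,3-dioxolan-2-yl)butoxy}dimethylsilane | CC1(CCC[C@H](O[Si](C)(C)C(C)(C)C)c2cc(CC=C(C)C)c(OCOC)c(OCOC)c2CC=C(C)C)OCCO1 | intermediate
16 | (6S)-6-Ar-6-(tert-butyldimethylsilyloxy)hexan-2-one | CC(=O)CCC[C@H](O[Si](C)(C)C(C)(C)C)c1cc(CC=C(C)C)c(OCOC)c(OCOC)c1CC=C(C)C | intermediate
17 | methyl acrylate | C=CC(=O)OC | starting material
18 | methyl (7S)-4-acetyl-7-Ar-7-(tert-butyldimethylsilyloxy)heptanoate (C4 epimers) | COC(=O)CCC(C(C)=O)CC[C@H](O[Si](C)(C)C(C)(C)C)c1cc(CC=C(C)C)c(OCOC)c(OCOC)c1CC=C(C)C | intermediate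
19 | 4-[(3S)-3-Ar-3-(tert-butyldimethylsilyloxy)propyl]cyclohexane-1,3-dione (C4 epimers) | O=C1CC(=O)C(CC[C@H](O[Si](C)(C)C(C)(C)C)c2cc(CC=C(C)C)c(OCOC)c(OCOC)c2CC=C(C)C)CC1 | intermediate
20 | 4-[(3S)-3-Ar-3-hydroxypropyl]cyclohexane-1,3-dione (C4 epimers) | O=C1CC(=O)C(CC[C@H](O)c2cc(CC=C(C)C)c(OCOC)c(OCOC)c2CC=C(C)C)CC1 | intermediate
21 | (2S)-2-Ar-2,3,4,4a,5,6-hexahydro-7H-chromen-7-one (C4a epimers) | O=C1C=C2O[C@H](c3cc(CC=C(C)C)c(OCOC)c(OCOC)c3CC=C(C)C)CCC2CC1 | intermediate
22 | (2S)-2-Ar-6-(phenylselanyl)-2,3,4,4a,5,6-hexahydro-7H-chromen-7-one (C4a and C6 epimers) | O=C1C=C2O[C@H](c3cc(CC=C(C)C)c(OCOC)c(OCOC)c3CC=C(C)C)CCC2CC1[Se]c1ccccc1 | intermediate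
23 | (2S)-2-Ar-6-(phenylseleninyl)-2,3,4,4a,5,6-hexahydro-7H-chromen-7-one (selenoxide, mixture of epimers) | O=C1C=C2O[C@H](c3cc(CC=C(C)C)c(OCOC)c(OCOC)c3CC=C(C)C)CCC2CC1[Se](=O)c1ccccc1 | intermediate
24 | (2S)-2-Ar-2,3,4,4a-tetrahydro-7H-chromen-7-one | O=C1C=CC2CC[C@@H](c3cc(CC=C(C)C)c(OCOC)c(OCOC)c3CC=C(C)C)OC2=C1 | intermediate
25 | (2S)-2-Ar-3,4-dihydro-2H-chromen-7-ol | CC(C)=CCc1cc([C@@H]2CCc3ccc(O)cc3O2)c(CC=C(C)C)c(OCOC)c1OCOC | intermediate
26 | Kazinol A, 4-[(2S)-7-hydroxy-3,4-dihydro-2H-chromen-2-yl]-3,6-bis(3-methylbut-2-enyl)benzene-1,2-diol | CC(C)=CCc1cc([C@@H]2CCc3ccc(O)cc3O2)c(CC=C(C)C)c(O)c1O | target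

Total step count: 14.
Longest linear sequence: 12 steps (steps 1 to 4 and 7 to 14 from 4-bromocatechol); steps 5 and 6 form a two-step side branch that joins at step 7.

Steps most likely to fail

1. Step 11 (key step). What may go wrong: Michael addition through the methyl carbon or at both alpha carbons, a second acrylate addition to the dione enolate, or anionic oligomerisation of the acrylate, so that the annulation is diverted to the 2-alkyl dione or to open-chain adducts. Fallback: ring A is brought in ready-made and alkylated at its alpha-prime carbon, which fixes the regiochemistry by construction. The fallback sets out from bromide 7 and returns at dione 19. Bromine–lithium exchange (n-BuLi, THF, −78 °C), transmetalation with ZnCl2 and Negishi acylation with 3-chloropropanoyl chloride under Pd(PPh3)4 catalysis should give 1-Ar-3-chloropropan-1-one F1. Corey–Bakshi–Shibata reduction ((R)-2-methyl-CBS-oxazaborolidine, catecholborane, toluene, −78 °C; catecholborane is chosen because it should not hydroborate the prenyl alkenes) should give (1S)-1-Ar-3-chloropropan-1-ol F2. Silylation as in step 9 should give tert-butyl[(1S)-1-Ar-3-chloropropoxy]dimethylsilane F3, and Finkelstein exchange (NaI, acetone, reflux) should give tert-butyl[(1S)-1-Ar-3-iodopropoxy]dimethylsilane F4. Stork–Danheiser alkylation of the lithium enolate of commercial 3-ethoxycyclohex-2-en-1-one (LiN(iPr)2, THF/DMPU, −78 to 0 °C) with this iodide should give 6-[(3S)-3-Ar-3-(tert-butyldimethylsilyloxy)propyl]-3-ethoxycyclohex-2-en-1-one F5, and hydrolysis of the vinylogous ester (1 M HCl, THF, 0 °C to rt) should give dione 19.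

2. Step 2. What may go wrong: leakage of one allyl group to C5 through a shift onto an oxygen-bearing carbon and a Cope step (para-Claisen pathway), or thermal degradation of the air-sensitive catechol, leading to regioisomeric mixtures. Fallback: C5 is blocked by a second bromine so that only the two ortho carbons can accept allyl, and the extra bromine is removed from a symmetric dibromide. The fallback sets out from 1 and returns at bromide 7. Bromination (Br2, AcOH, rt) should give 4,5-dibromobenzene-1,2-diol F6, and allylation as in step 1 should give 1,2-dibromo-4,5-bis(prop-2-enyloxy)benzene F7. Double Claisen rearrangement as in step 2, now with both para positions occupied, should give 4,5-dibromo-3,6-di(prop-2-enyl)benzene-1,2-diol F8. Protection as in step 3 should give 1,2-dibromo-4,5-bis(methoxymethoxy)-3,6-di(prop-2-enyl)benzene F9, and cross-metathesis as in step 4 should give 1,2-dibromo-4,5-bis(methoxymethoxy)-3,6-bis(3-methylbut-2-enyl)benzene F10, in which the two bromines are equivalent. A single bromine–magnesium exchange (i-PrMgCl·LiCl, THF, −15 °C) followed by protonation with MeOH should return bromide 7.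

3. Step 13. What may go wrong: competing addition of the selenenyl bromide or of the selenenic acid by-product to the prenyl alkenes, or enolisation at a position other than C6. Fallback: Saegusa–Ito dehydrosilylation, which uses no electrophilic chalcogen and no oxidant other than the palladium salt. The fallback sets out from 21 and returns at 25. Enolisation and trapping (LiN(iPr)2, then Me3SiCl, THF, −78 °C) should give the silyl dienol ether (2S)-2-Ar-7-(trimethylsilyloxy)-3,4,4a,5-tetrahydro-2H-chromene F11. Pd(OAc)2 (1 equiv, MeCN, rt) should then form a divalent palladium enolate that undergoes beta-hydride elimination to dienone 24, which tautomerises to 25.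

Further compounds
F1 | step 11 | 1-[3,4-bis(methoxymethoxy)-2,5-bis(3-methylbut-2-enyl)phenyl]-3-chloropropan-1-one | O=C(CCCl)c1cc(CC=C(C)C)c(OCOC)c(OCOC)c1CC=C(C)C
F2 | step 11 | (1S)-1-[3,4-bis(methoxymethoxy)-2,5-bis(3-methylbut-2-enyl)phenyl]-3-chloropropan-1-ol | ClCC[C@H](O)c1cc(CC=C(C)C)c(OCOC)c(OCOC)c1CC=C(C)C
F3 | step 11 | tert-butyl{(1S)-1-[3,4-bis(methoxymethoxy)-2,5-bis(3-methylbut-2-enyl)phenyl]-3-chloropropoxy}dimethylsilane | ClCC[C@H](O[Si](C)(C)C(C)(C)C)c1cc(CC=C(C)C)c(OCOC)c(OCOC)c1CC=C(C)C
F4 | step 11 | tert-butyl{(1S)-1-[3,4-bis(methoxymethoxy)-2,5-bis(3-methylbut-2-enyl)phenyl]-3-iodopropoxy}dimethylsilane | ICC[C@H](O[Si](C)(C)C(C)(C)C)c1cc(CC=C(C)C)c(OCOC)c(OCOC)c1CC=C(C)C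
F5 | step 11 | 6-[(3S)-3-[3,4-bis(methoxymethoxy)-2,5-bis(3-methylbut-2-enyl)phenyl]-3-(tert-butyldimethylsilyloxy)propyl]-3-ethoxycyclohex-2-en-1-one | CCOC1=CC(=O)C(CC[C@H](O[Si](C)(C)C(C)(C)C)c2cc(CC=C(C)C)c(OCOC)c(OCOC)c2CC=C(C)C)CC1
F6 | step 2 | 4,5-dibromobenzene-1,2-diol | Oc1cc(Br)c(Br)cc1O
F7 | step 2 | 1,2-dibromo-4,5-bis(prop-2-enyloxy)benzene | C=CCOc1cc(Br)c(Br)cc1OCC=C
F8 | step 2 | 4,5-dibromo-3,6-di(prop-2-enyl)benzene-1,2-diol | Oc1c(O)c(CC=C)c(Br)c(Br)c1CC=C
F9 | step 2 | 1,2-dibromo-4,5-bis(methoxymethoxy)-3,6-di(prop-2-enyl)benzene | COCOc1c(OCOC)c(CC=C)c(Br)c(Br)c1CC=C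
F10 | step 2 | 1,2-dibromo-4,5-bis(methoxymethoxy)-3,6-bis(3-methylbut-2-enyl)benzene | COCOc1c(OCOC)c(CC=C(C)C)c(Br)c(Br)c1CC=C(C)C
F11 | step 13 | (2S)-2-[3,4-bis(methoxymethoxy)-2,5-bis(3-methylbut-2-enyl)phenyl]-7-(trimethylsilyloxy)-3,4,4a,5-tetrahydro-2H-chromene | C[Si](C)(C)OC1=CCC2CC[C@@H](c3cc(CC=C(C)C)c(OCOC)c(OCOC)c3CC=C(C)C)OC2=C1
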